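Of the 0.050 M of electrophile charged, the amount that counted was the amount gone, the charge minus what still stood, so I read the earlier runs for that amount.

| flask | electrophile | nucleophile | remark | time |
|---|---|---|---|---|
| oak | 0.050 M (fed, over 3.0 h) | 0.044 M | run made earlier; the fed solution adds 0.25 times the starting volume |  |
| larch | 0.050 M (fed, over 3.0 h) | 0.059 M | run made earlier; the fed solution adds 0.25 times the starting volume |  |
| ash | 0.050 M (fed, over 3.0 h) | 0.085 M | run made earlier; the fed solution adds 0.25 times the starting volume |  |
| autumn | 0.050 M (fed, over 3.0 h) | 0.0500 M | the fed solution adds 0.25 times the starting volume | 15 h |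
| winter | 0.050 M (fed, over 3.0 h) | 0.0750 M | the fed solution adds 0.25 times the starting volume | 15 h |

| run | time / h | electrophile / % | target / % |
|---|---|---|---|
| oak | 1.33 | 34.0 | 6.3 |
| oak | 2.50 | 69.5 | 4.1 |
| oak | 4.00 | 84.1 | 2.1 |
| oak | 8.00 | 82.0 | 1.9 |
| oak | 15.0 | 78.6 | 1.4 |
| larch | 1.33 | 33.1 | 5.8 |
| larch | 2.50 | 67.8 | 4.6 |
| larch | 4.00 | 82.2 | 1.7 |
| larch | 8.00 | 80.3 | 1.1 |
| larch | 15.0 | 77.2 | 1.0 |
| ash | 1.33 | 32.2 | 7.3 |
| ash | 4.00 | 80.9 | 3.3 |
| ash | 8.00 | 79.4 | 2.5 |
| ash | 10.0 | 78.0 | 1.8 |
| ash | 15.0 | 75.5 | 1.5 |

(each reading ± 0.5 percentage points)

- charges are per starting volume, the dose included; the dosed solution carries all of it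
- percentages count the whole charge, also what has not yet gone in

* part of the electrophile that has reacted at the end, autumn
* part of the electrophile that has reacted at the end, winter
* what raising the concentration of nucleophile from its lowest to its highest value here does to the part of the electrophile that has reacted (changes below 5 percentage points count as none) (it falls / it rises / no change)

The first rung was the feed itself: in the oak run at 1.33 h, 44.3% of the charge had gone in and 34.0% was read, so about 10 percentage points had reacted while dosing ran. The next rung took hours: the oak target sank from 6.3% to 2.1% by 4.00 h, and that last reading stood below the 15.9% of electrophile gone by then, so the rest of what had reacted lay in species I did not read.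

The last rung was the fall after the feed. Averaged over the runs, from 4.00 h to the last reading, electrophile lost 0.00482 h⁻¹ of the charge; this mean fall per hour I called the drain. Its emptying time, 207 h, was far longer than 15 h, which is why I dared a straight line. Replacing the oak curve by its mean cost, as far as the oak readings showed, 0.43 points over that stretch, less than the scatter of one reading.

Interpolating the amount gone at 4.00 h in c(nucleophile) gave 16.7% for autumn and 18.6% for winter, and the drain added 5.3 points to each, so I reckoned 22.0% and 23.9%, a gap smaller than 5 points. The forecast said 22%, 23.9% and no change: “Both new runs fall inside this range, so I interpolate”.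

The flasks gave 21.9% for autumn and 23.8% for winter, no change at 1.9 points.

    electrophile + target → side product (k = 7.10 M⁻¹ h⁻¹)
    nucleophile + acid set free ⇌ protonated nucleophile, settled at all times (K = 1.40 × 10⁵ M⁻¹)
    2 nucleophile → self-condensation product (k = 44.0 M⁻¹ h⁻¹)
    electrophile + nucleophile → acid set free + target (k = 61.0 M⁻¹ h⁻¹)
    target ⇌ isomer of the product (K = 5.40, k = 0.770 h⁻¹)

In autumn at the end the nucleophile, the limiting reagent, stood free at 0.0445% of its charge, with 78% of the electrophile still there. The drain, run from the 84.4% of electrophile in autumn at 3.00 h, reached 78.6% at 15.0 h, where 78.1% stood. Run back from the end of winter to 6.0 h, it gave 19.5% reacted, and that winter flask read at 6.0 h stood at 19.6%.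

The runs were generated by integration with constants of no real substance; the scatter is artificial.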